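## Structural features

The target is monocyclic: a single cyclohex-4-ene ring in which C6, C1, C2 and C3 all carry oxygen and C1 also carries the one-carbon branch C7. C1 is a fully substituted carbinol (tertiary OH and CH2OBz) lying between C6 (free allylic OH) and C2 (acetate), and C2 is followed by C3 (allylic benzoate). The four stereocentres are therefore contiguous, (1R,2S,3R,6S), with O1/O2 cis, O2/O3 trans and O1/O6 trans (C7 cis to O3 and to O6). Five oxygens carry three kinds of substituent: benzoates on O3 and O7, an acetate on O2, and hydrogen on O1 and O6. The fragile features are the two allylic C–O bonds flanking the C4=C5 alkene (ionisation, elimination towards an arene) and the esters next to free hydroxyls, which can migrate under base, so strong base, hydride and fluoride are excluded once the esters are on. The real difficulty is double: building the quaternary carbinol C1 in a fixed relation to C2, C3 and C6, and placing three different groups on five oxygens with few protecting-group steps. The key step exploits the fact that the chain C7–C1–C2–C3–C4 maps onto C1–C5 of D-gluconic acid. Sugar C3 and C4 already have the configurations of ring C2 and C3, the lactone α-carbon (sugar C2) becomes the quaternary C1, and the lactone oxygen on sugar C5 is the departing end of a [3,3] shift that joins C1 to C6, creates C4=C5 and excises the ring oxygen.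

## Logic of the disconnections

18 ⇒ 17. Cut: the O6–benzyl bond. O6 and O3 are both secondary allylic oxygens and cannot be told apart by acylation, so O6 must stay etherified from the moment it is introduced until all esters are on. The gain is that the ester pattern becomes a question of O1, O2, O3 and O7 only. The forward cleavage must be non-basic and non-reducing, which an oxidative debenzylation satisfies.

17 ⇒ 16 ⇒ 15. Cut: the O2–acetyl bond, then the O3–benzoyl and O7–benzoyl bonds. In 15 the four hydroxyls differ sterically (primary O7, allylic secondary O3, secondary O2 wedged between C1 and C3, tertiary O1), so they can be acylated in order of reactivity. The gain is that five oxygens are dressed in two steps with no extra protecting group. The demand is that benzoylation stops after O7 and O3 and that acetylation causes no acyl shift.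

15 ⇒ 14 ⇒ 13. Cut: three O–Si bonds, then the two C7–H bonds (alcohol back to acid). All silyl groups are removed directly after the reduction, before any ester exists. This makes silyl migration during the hydride step harmless and allows fluoride to be used freely, and it shortens the sequence from the rearranged acid to the target to five steps. The demand is reduction of a hindered α-silyloxy acid and complete desilylation, the tertiary ether included.

13 ⇒ 10 (through 12 and 11). Cut: the ring bond C1–C6, with reconnection of a carboxyl oxygen to ring C4 and shift of the alkene from C4=C5 to C5=C6, that is, the retro-[3,3] step. This turns the carbocycle with its quaternary centre into a pyranoid lactone whose stereocentres come from the chiral pool. The gain is one ring, one C–C bond and two stereocentres (C1, C6) in one step, both dictated by one existing centre and one alkene geometry. The demand is clean O-silylation of a β-oxygenated lactone enolate and an enol ether of pure E geometry, since the Z isomer would lead to the C6 epimer.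

10 ⇒ 9 ⇒ 8 + 4. Cut: the side-chain C6=C7 double bond (sugar numbering), in two stages. A two-stage phosphine oxide olefination lets the alkene geometry be fixed by separating diastereomeric adducts before a stereospecific elimination. The gain is that 8 is simply the sugar lactone at the aldehyde level of C6. The demand is that carbonyl addition outruns enolisation of 8 and that the elimination does not scramble.

8 ⇒ 7 ⇒ 5 + 6. Cut: the C6 oxidation level back to a silyl ether, then four O–Si bonds. One silyl reagent protects O2–O4 and at the same time activates O6, because a primary triethylsilyl ether can be oxidised directly. The gain is 5, a commodity lactone. Its C3 and C4 are used as they are, its C5 is the source of chirality transfer, and its C2 is erased on enolisation, so epimerisation there is harmless. The demand is that C5 of 8 keeps its configuration.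

4 ⇒ 3 + 2; 2 ⇒ 1. Cut: the O–CH2(P) bond, then the O–S bond. The phosphine oxide reagent is assembled by alkoxide displacement of a sulfonate, which avoids carcinogenic chloromethyl ethers. The demand is substitution at carbon in preference to attack at sulfur.

## Other disconnections considered

Alternative 1: The cut is at the C2–O and C3–O bonds. Ring and C7 come from a prochiral arene-derived dienol, (1-hydroxycyclohexa-2,5-dien-1-yl)methyl benzoate A1, and oxygen is added to one of its two enantiotopic alkenes. The forward key step would be a hydroxyl-directed epoxidation with Hf(OtBu)4 (tetravalent hafnium), a chiral bishydroxamic acid and cumene hydroperoxide, giving the syn epoxy alcohol A2 and fixing C1, C2 and C3 at once.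
- In favour: no ring has to be formed, A1 is a few steps from a Birch reduction, the step is catalytic and A2 already carries the C7 benzoate. Opening the oxirane of A2 with benzoate at C3 (away from the quaternary carbon, trans-diaxial) would place the C3 benzoate and the C2 hydroxyl unambiguously. On step count and on O2/O3 differentiation this plan is the better one.
- Against: A1 is a doubly allylic tertiary alcohol that can lose water and aromatise under a Lewis acid. Desymmetrisation of such a cyclic substrate lies at the edge of what this catalyst class is known for, and the absolute configuration would rest on catalyst selectivity. The alkene left in A2 is C5=C6, so it must still be transposed to C4=C5 with introduction of O6. A singlet-oxygen ene reaction has forced regiochemistry, but its facial bias, steered by the C1 hydroxyl, would tend to put O6 cis to O1, the opposite of what is required.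
- Comparison: both plans rely on intramolecular delivery (a metal-bound hydroxyl there, a tethered enol ether here). The chosen plan is the more secure on stereochemistry, since it takes C2 and C3 from the sugar and sets C1 and C6 together.

Alternative 2: The cut is at C2–C3 and C6–C1, a [4+2] retron. The diene (1E,3E)-4-(tert-butyldimethylsilyloxy)buta-1,3-dien-1-yl benzoate A3 would supply C3–C6 with the C3 benzoate in place. A vinylene carbonate carrying an N-acyl oxazolidinone, A4, would supply C1, C2 and C7. The forward key step would be an endo Diels–Alder reaction under [Cu(t-Bu-box)](SbF6)2 (divalent copper, ligand of the appropriate hand), bound in a bidentate way by the imide, to give adduct A5.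
- In favour: it is the most convergent plan, making two C–C bonds, the alkene and four stereocentres in one step. Relative configuration is encoded in alkene geometry (cis carbonate, E,E diene, endo acyl group), the same principle as in the chosen key step. On convergence and step economy it is the better plan, and on relative stereocontrol the equal.
- Against: A4 is a doubly oxygen-substituted, electronically deactivated trisubstituted dienophile that must form a quaternary carbon, and it is a sensitive, little-known compound. Regiochemistry depends on the silyloxy terminus of A3 out-directing the benzoyloxy terminus, which is a modest difference, and the Lewis acid may desilylate A3. After the cycloaddition the imide must be reduced beside a benzoate and a carbonate and O1/O2/O7 must be differentiated, which erodes the step advantage.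
- Comparison: both key steps are concerted six-electron processes. The chosen one is intramolecular, needs no catalyst control and takes its absolute configuration from the chiral pool, so it is the safer. Alternative 2 would be the shorter if A4 behaves.

Alternative 3: The cut is at C1–C2. The precursor is the open-chain (Z)-keto aldehyde A6 with the aldehyde at C2 and the ketone at C1. The forward key step would be a ketyl coupling with SmI2 (divalent samarium) and t-BuOH at low temperature, closing the ring as the cis-1,2-diol A7 through a chelate in which trivalent samarium bridges both oxygens, each new hydroxyl trans to its neighbouring ether.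
- In favour: pinacol closures of sugar-derived dicarbonyl compounds to cis-diols are well precedented and the Z alkene preorganises the chain. A7 has differentiated oxygens (free O1/O2 diol, one kind of ether on O3 and O7, a silyl ether on O6), which maps onto the ester pattern of the target more cleanly than the three equal silyl ethers of 13. On protecting-group logic alternative 3 is the better.
- Against: A6 is a doubly α-oxygenated, β,γ-unsaturated dicarbonyl compound, prone to epimerisation at C3 and C6, to conjugation and to Z-to-E isomerisation. Both stereocentres and the Z alkene must be built beforehand in an acyclic setting. A ketone–aldehyde coupling to a tetrasubstituted carbinol is slower than a dialdehyde coupling, SmI2 can instead cleave the α C–O bonds, and the reagent is used in excess.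
- Comparison: alternative 3 creates C1 and C2 and inherits C3 and C6; the chosen plan creates C1 and C6 and inherits C2 and C3 from a cheap sugar with no asymmetric step. A chelate-controlled radical coupling has more competing channels than a concerted chirality transfer, and the chosen plan should be the shorter.

Key step: step 7

**Remarks on the chemistry**
- Naming: the precursor of the key step keeps an oxygen on C7 (the enol ether), so it is a 6-deoxy-hept-6-enono-1,5-lactone; a 6,7-dideoxy name would not fit it. The structures of 10 and 13 were checked centre by centre against the D-gluco configuration and against the target.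
- Assumption: the threo adduct 9 is drawn as its (6R,7S) isomer; the (6S,7R) isomer eliminates to the same E enol ether and is carried along with it.
- Step 3 consumes four equivalents of 6, one per hydroxyl. One stands on the Reactants line and the other three on the line of reagents that add atoms.
- Anions and onium salts generated and consumed within one step (lithiated phosphine oxide, sodium alkoxide, chlorosulfonium salt) are treated as reagents of that step and are not numbered.
- Ring numbering (C1 quaternary, C2, C3, C4=C5, C6, branch C7) is that of the target and is used for the carbocycles; sugar numbering is used for the lactones. Where both occur in one step, each locant is marked "ring" or "sugar".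

## Steps

Step 1
Reactants: 1 (hydroxymethyl)diphenylphosphine oxide
Product: 2 (diphenylphosphoryl)methyl 4-methylbenzenesulfonate
Conditions: TsCl, Et3N, DMAP (cat.), CH2Cl2, 0 °C → rt
Reagents that add atoms: 4-methylbenzenesulfonyl chloride, Cc1ccc(cc1)S(Cl)(=O)=O
Why: O-sulfonylation of a primary alcohol under amine base; the mild base avoids loss of formaldehyde from the α-hydroxy phosphine oxide.

Step 2
Reactants: 3 4-methoxybenzyl alcohol; 2 (diphenylphosphoryl)methyl 4-methylbenzenesulfonate
Product: 4 [(4-methoxybenzyloxy)methyl]diphenylphosphine oxide
Conditions: 3, NaH, THF/DMF, 0 °C; then 2, rt → 50 °C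
Reagents that add atoms: none
Why: Williamson-type SN2 displacement of the sulfonate by the alkoxide, the C–O construction that is routine for (sulfonyloxymethyl)phosphoryl compounds; it avoids chloromethyl ethers.

Step 3
Reactants: 5 D-glucono-1,5-lactone; 6 chlorotriethylsilane
Product: 7 2,3,4,6-tetra-O-triethylsilyl-D-glucono-1,5-lactone
Conditions: Et3SiCl (4.6 equiv in all), imidazole, DMF, 0 °C → rt
Reagents that add atoms: chlorotriethylsilane (three further equivalents), CC[Si](Cl)(CC)CC.CC[Si](Cl)(CC)CC.CC[Si](Cl)(CC)CC
Why: Exhaustive O-silylation of the four hydroxyls, which consumes four equivalents of 6, under a mild amine base that keeps the δ-lactone closed; no stereocentre is touched.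

Step 4
Reactants: 7 2,3,4,6-tetra-O-triethylsilyl-D-glucono-1,5-lactone
Product: 8 2,3,4-tri-O-triethylsilyl-6-aldehydo-D-glucono-1,5-lactone (C6 is a formyl group)
Conditions: (COCl)2, DMSO, CH2Cl2, −78 → −35 °C; then Et3N, −78 → 0 °C; used crude
Reagents that add atoms: none
Why: Swern conditions cleave a primary triethylsilyl ether in situ and oxidise it to the aldehyde while secondary silyl ethers survive (direct Swern oxidation of primary silyl ethers). Low temperature and immediate use protect the C5 stereocentre.

Step 5
Reactants: 4 [(4-methoxybenzyloxy)methyl]diphenylphosphine oxide; 8 2,3,4-tri-O-triethylsilyl-6-aldehydo-D-glucono-1,5-lactone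
Product: 9 threo β-hydroxy phosphine oxide: the tri-O-triethylsilyl lactone whose C5 carries CH(OH)–CH(OCH2C6H4OMe-4)–P(O)Ph2, drawn as the (6R,7S) isomer
Conditions: 4, LiN(iPr)2, THF, −78 °C; then 8, −78 °C; AcOH quench at −78 °C; threo adducts separated from erythro adducts by chromatography
Reagents that add atoms: none
Why: First stage of a Horner–Wittig olefination: the lithiated α-alkoxy phosphine oxide adds to the aldehyde far faster than to the lactone, and lithium alkoxides of such adducts do not eliminate, so the diastereomers can be separated. Only the threo pair is taken on; both new centres are destroyed in step 6.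

Step 6
Reactants: 9 threo β-hydroxy phosphine oxide
Product: 10 6-deoxy-7-O-(4-methoxybenzyl)-2,3,4-tri-O-triethylsilyl-D-gluco-hept-6(E)-enono-1,5-lactone
Conditions: KN(SiMe3)2 (1.05 equiv), THF, −78 → 0 °C
Reagents that add atoms: none
Why: Second stage of the Horner–Wittig olefination: stereospecific syn elimination of diphenylphosphinate from the potassium alkoxide of the threo adduct should give the E enol ether only.

Step 7
Reactants: 10 6-deoxy-7-O-(4-methoxybenzyl)-2,3,4-tri-O-triethylsilyl-D-gluco-hept-6(E)-enono-1,5-lactone
Product: 13 6-(4-methoxybenzyloxy)-1,2,3-tris(triethylsilyloxy)cyclohex-4-ene-1-carboxylic acid (ring configuration as in 18: O1 cis to O2; O3 and O6 on the opposite face), via silyl ketene acetal 11 (not isolated), via trimethylsilyl ester 12 (not isolated)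
Conditions: Me3SiCl, Et3N, KN(SiMe3)2 added last (internal quench), THF, −78 °C; then PhMe, 80 °C; aq. citric acid work-up
Reagents that add atoms: none
Why: KN(SiMe3)2 removes the proton on sugar C2 of 10 with Me3SiCl already present, so the enolate is O-silylated as it forms and the endocyclic silyl ketene acetal 11 is reached before the silyloxy group on sugar C3 (equatorial, poorly aligned with the enolate π system) can be expelled. On warming, 11 should undergo a concerted suprafacial [3,3]-sigmatropic shift in which sugar C2 bonds to sugar C7 while the bond between sugar C5 and the lactone ring oxygen breaks; the closest known reaction type is the Ireland–Claisen rearrangement of 6-alkenyl lactone silyl ketene acetals to cycloalkene carboxylic acids, and C–C bond formation at the oxygen-bearing carbon of an enol ether is the event known from ester enolate Claisen rearrangements of glycal esters. Ring closure: the carbocycle (sugar C2–C3–C4–C5=C6–C7) closes by the sigmatropic shift itself through a boat-shaped, bicyclo[2.2.2]octane-like transition state, the only arrangement in which the tethered enol ether reaches the ketene acetal, and the new ring alkene is therefore cis. Stereocentre at ring C1 (sugar C2): the side chain hangs from sugar C5 on the lactone face that also carries the oxygen on sugar C3, so bonding can occur on that face only, which places the carboxyl carbon trans to the ring C2 oxygen and cis to the ring C3 oxygen. Stereocentre at ring C6 (sugar C7): the E geometry holds the 4-methoxybenzyloxy group in the outer position of the boat, on the side of the departing carboxylate bridge, so that it ends up cis to the carboxyl carbon and trans to the ring C1 oxygen. The selectivity needed is complete transfer of chirality from sugar C5 together with retention of the E geometry; the cyclic tether secures the first and geometrically pure 10 the second, while the donor oxygen at the bond-forming terminus should lower the barrier. Mild acidic work-up hydrolyses the silyl ester 12 to 13 without touching the triethylsilyl ethers.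

Step 8
Reactants: 13 6-(4-methoxybenzyloxy)-1,2,3-tris(triethylsilyloxy)cyclohex-4-ene-1-carboxylic acid
Product: 14 [6-(4-methoxybenzyloxy)-1,2,3-tris(triethylsilyloxy)cyclohex-4-en-1-yl]methanol (ring configuration unchanged)
Conditions: LiAlH4, THF, 0 → 40 °C; H2O/aq. NaOH work-up
Reagents that add atoms: none
Why: Hydride reduction of a carboxylic acid to the primary alcohol; ethers and the isolated alkene are inert. Any silyl shift towards O7 is harmless because all silyl groups are removed in step 9.

Step 9
Reactants: 14 [6-(4-methoxybenzyloxy)-1,2,3-tris(triethylsilyloxy)cyclohex-4-en-1-yl]methanol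
Product: 15 1-(hydroxymethyl)-6-(4-methoxybenzyloxy)cyclohex-4-ene-1,2,3-triol (ring configuration unchanged)
Conditions: Bu4NF (4 equiv), THF, 0 °C → rt
Reagents that add atoms: none
Why: Fluoride cleaves all three Si–O bonds, the tertiary one included; no ester is present yet, so the basic fluoride can do no harm.

Step 10
Reactants: 15 1-(hydroxymethyl)-6-(4-methoxybenzyloxy)cyclohex-4-ene-1,2,3-triol
Product: 16 [3-(benzoyloxy)-1,2-dihydroxy-6-(4-methoxybenzyloxy)cyclohex-4-en-1-yl]methyl benzoate
Conditions: BzCl (2.1 equiv), pyridine/CH2Cl2, −40 → 0 °C
Reagents that add atoms: benzoyl chloride, O=C(Cl)c1ccccc1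
Why: Rate-controlled acylation: the primary O7–H reacts first, then the allylic O3–H, which has only one substituted neighbour. O2–H is wedged between the quaternary C1 and C3, and the tertiary O1–H is inert to BzCl/pyridine.

Step 11
Reactants: 16 [3-(benzoyloxy)-1,2-dihydroxy-6-(4-methoxybenzyloxy)cyclohex-4-en-1-yl]methyl benzoate
Product: 17 [2-acetoxy-3-(benzoyloxy)-1-hydroxy-6-(4-methoxybenzyloxy)cyclohex-4-en-1-yl]methyl benzoate
Conditions: Ac2O (1.5 equiv), pyridine, DMAP (cat.), CH2Cl2, 0 °C → rt
Reagents that add atoms: acetic anhydride, CC(=O)OC(C)=O
Why: DMAP-catalysed acetylation of the only remaining secondary hydroxyl; a tertiary alcohol does not acylate with a small excess of anhydride at this temperature.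

Step 12
Reactants: 17 [2-acetoxy-3-(benzoyloxy)-1-hydroxy-6-(4-methoxybenzyloxy)cyclohex-4-en-1-yl]methyl benzoate
Product: 18 [(1R,2S,3R,6S)-2-acetoxy-3-(benzoyloxy)-1,6-dihydroxycyclohex-4-en-1-yl]methyl benzoate (target)
Conditions: DDQ, CH2Cl2/pH 7 phosphate buffer (10:1), 0 °C
Reagents that add atoms: none
Why: Oxidative cleavage of the 4-methoxybenzyl ether (hydride abstraction at the electron-rich benzylic carbon, then hydrolysis of the oxocarbenium ion by water). Esters, alkene and tertiary alcohol are untouched, and the buffered wet medium suppresses acyl migration and acetal formation with O1.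

## Compound list

1 | (hydroxymethyl)diphenylphosphine oxide | O=P(CO)(c1ccccc1)c1ccccc1 | starting material
2 | (diphenylphosphoryl)methyl 4-methylbenzenesulfonate | Cc1ccc(cc1)S(=O)(=O)OCP(=O)(c1ccccc1)c1ccccc1 | intermediate
3 | 4-methoxybenzyl alcohol | COc1ccc(CO)cc1 | starting material
4 | [(4-methoxybenzyloxy)methyl]diphenylphosphine oxide | COc1ccc(COCP(=O)(c2ccccc2)c2ccccc2)cc1 | intermediate
5 | D-glucono-1,5-lactone | O=C1[C@H](O)[C@@H](O)[C@H](O)[C@@H](CO)O1 | starting material
6 | chlorotriethylsilane | CC[Si](Cl)(CC)CC | starting material
7 | 2,3,4,6-tetra-O-triethylsilyl-D-glucono-1,5-lactone | O=C1[C@H](O[Si](CC)(CC)CC)[C@@H](O[Si](CC)(CC)CC)[C@H](O[Si](CC)(CC)CC)[C@@H](CO[Si](CC)(CC)CC)O1 | intermediate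
8 | 2,3,4-tri-O-triethylsilyl-6-aldehydo-D-glucono-1,5-lactone | O=C1[C@H](O[Si](CC)(CC)CC)[C@@H](O[Si](CC)(CC)CC)[C@H](O[Si](CC)(CC)CC)[C@@H](C=O)O1 | intermediate
9 | threo β-hydroxy phosphine oxide, (6R,7S)-7-(diphenylphosphoryl)-7-O-(4-methoxybenzyl)-2,3,4-tri-O-triethylsilyl-heptono-1,5-lactone, D-gluco at C2–C5 | O=C1[C@H](O[Si](CC)(CC)CC)[C@@H](O[Si](CC)(CC)CC)[C@H](O[Si](CC)(CC)CC)[C@@H]([C@@H](O)[C@@H](OCc2ccc(OC)cc2)P(=O)(c2ccccc2)c2ccccc2)O1 | intermediate
10 | 6-deoxy-7-O-(4-methoxybenzyl)-2,3,4-tri-O-triethylsilyl-D-gluco-hept-6(E)-enono-1,5-lactone | O=C1[C@H](O[Si](CC)(CC)CC)[C@@H](O[Si](CC)(CC)CC)[C@H](O[Si](CC)(CC)CC)[C@@H](/C=C/OCc2ccc(OC)cc2)O1 | intermediate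
11 | endocyclic 1-O-trimethylsilyl ketene acetal of 10 (C1=C2, not isolated) | C[Si](C)(C)OC1=C(O[Si](CC)(CC)CC)[C@@H](O[Si](CC)(CC)CC)[C@H](O[Si](CC)(CC)CC)[C@@H](/C=C/OCc2ccc(OC)cc2)O1 | intermediate
12 | trimethylsilyl ester of 13 (not isolated) | CC[Si](CC)(CC)O[C@H]1[C@H](O[Si](CC)(CC)CC)C=C[C@H](OCc2ccc(OC)cc2)[C@]1(O[Si](CC)(CC)CC)C(=O)O[Si](C)(C)C | intermediate
13 | 6-(4-methoxybenzyloxy)-1,2,3-tris(triethylsilyloxy)cyclohex-4-ene-1-carboxylic acid, ring configuration as in the target | CC[Si](CC)(CC)O[C@H]1[C@H](O[Si](CC)(CC)CC)C=C[C@H](OCc2ccc(OC)cc2)[C@]1(O[Si](CC)(CC)CC)C(=O)O | intermediate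
14 | [6-(4-methoxybenzyloxy)-1,2,3-tris(triethylsilyloxy)cyclohex-4-en-1-yl]methanol | CC[Si](CC)(CC)O[C@H]1[C@H](O[Si](CC)(CC)CC)C=C[C@H](OCc2ccc(OC)cc2)[C@]1(O[Si](CC)(CC)CC)CO | intermediate
15 | 1-(hydroxymethyl)-6-(4-methoxybenzyloxy)cyclohex-4-ene-1,2,3-triol | O[C@H]1[C@H](O)C=C[C@H](OCc2ccc(OC)cc2)[C@]1(O)CO | intermediate
16 | [3-(benzoyloxy)-1,2-dihydroxy-6-(4-methoxybenzyloxy)cyclohex-4-en-1-yl]methyl benzoate | O[C@H]1[C@H](OC(=O)c2ccccc2)C=C[C@H](OCc2ccc(OC)cc2)[C@]1(O)COC(=O)c1ccccc1 | intermediate
17 | [2-acetoxy-3-(benzoyloxy)-1-hydroxy-6-(4-methoxybenzyloxy)cyclohex-4-en-1-yl]methyl benzoate | CC(=O)O[C@H]1[C@H](OC(=O)c2ccccc2)C=C[C@H](OCc2ccc(OC)cc2)[C@]1(O)COC(=O)c1ccccc1 | intermediate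
18 | [(1R,2S,3R,6S)-2-acetoxy-3-(benzoyloxy)-1,6-dihydroxycyclohex-4-en-1-yl]methyl benzoate | CC(=O)O[C@H]1[C@H](OC(=O)c2ccccc2)C=C[C@H](O)[C@]1(O)COC(=O)c1ccccc1 | target

## Step count and least certain steps

Total: 12 steps (two for the phosphine oxide reagent, ten from the sugar lactone). Longest linear sequence: 10 steps (5 to 18 through steps 3–12; the branch from 1 through steps 1, 2 and 5–12 is equally long).

Step 7 (key step). Two processes may defeat it. One is expulsion of the silyloxy group on sugar C3 from the potassium enolate before O-silylation; the internal quench is meant to prevent this. The other, more specific to this substrate, is slow bond formation between a fully substituted ketene acetal carbon and an oxygen-bearing alkene terminus, so that desilylation or decomposition of 11 competes on heating. The fallback sets out from 8 and comes back at 18; it removes the oxygen from the migrating terminus and introduces O6 after the ring is made. Methylenation of 8 (Ph3P=CH2, THF, −78 °C) would give 6,7-dideoxy-2,3,4-tri-O-triethylsilyl-D-gluco-hept-6-enono-1,5-lactone F1, the plain 6-vinyl lactone for which the boat rearrangement has its closest precedent. The conditions of step 7 would give 1,2,3-tris(triethylsilyloxy)cyclohex-4-ene-1-carboxylic acid F2, and those of steps 8 and 9 [1,2,3-tris(triethylsilyloxy)cyclohex-4-en-1-yl]methanol F3 and 1-(hydroxymethyl)cyclohex-4-ene-1,2,3-triol F4. The conditions of steps 10 and 11 would give [3-(benzoyloxy)-1,2-dihydroxycyclohex-4-en-1-yl]methyl benzoate F5 and [2-acetoxy-3-(benzoyloxy)-1-hydroxycyclohex-4-en-1-yl]methyl benzoate F6. Allylic hydroxylation of the C6 methylene of F6 (SeO2, t-BuOOH, CH2Cl2) would then give 18. The ene step is expected to take the pseudoaxial C6 hydrogen, trans to the pseudoaxial O1, and to return oxygen to that face, while the C3–H is deactivated by its benzoate. Facial selectivity at C6 is the weak point of this detour.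

Step 5 (with step 6). The addition may give an unfavourable threo/erythro distribution, and only the threo pair leads to the E enol ether. The basic phosphoryl anion may also epimerise C5 or eliminate the C4 silyloxy group of 8. In step 6, silyl migration to the alkoxide or reversal of the addition may erode stereospecificity. The fallback sets out from 8 and comes back at 10, replacing the basic olefination by an E-selective, non-basic C–C then C–O construction. CrCl2 (divalent chromium), LiI and Cl2CHB(pin) in THF (Takai-type boron olefination) would convert 8 into 6,7-dideoxy-7-(4,4,5,5-tetramethyl-1,3,2-dioxaborolan-2-yl)-2,3,4-tri-O-triethylsilyl-D-gluco-hept-6(E)-enono-1,5-lactone F7. A Chan–Lam-type coupling of F7 with 3, mediated by Cu(OAc)2 (divalent copper) and Et3N at rt, proceeds with retention of alkene geometry and would give 10 without passing through 9.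

Step 4. β-Elimination across C4–C5 or epimerisation at C5 of the α-alkoxy aldehyde may occur when Et3N is added, and secondary silyl ethers may be lost during activation. The fallback sets out from 7 and comes back at 8, separating deprotection from oxidation and using no base. Selective cleavage of the primary silyl ether (HF·pyridine buffered with pyridine, THF, 0 °C) would give 2,3,4-tri-O-triethylsilyl-D-glucono-1,5-lactone F8, which Dess–Martin periodinane with NaHCO3 in CH2Cl2 would oxidise to 8.

Step 10. Discrimination between O3 and O2 may be incomplete (over-benzoylation or a benzoate on O2), and base may induce a benzoyl shift from O3 to O2. The fallback sets out from 14 and comes back at 17; it fixes the regiochemistry by temporary cyclic protection instead of relative rates. Benzoylation of the primary hydroxyl of 14 (BzCl, pyridine, DMAP) would give [6-(4-methoxybenzyloxy)-1,2,3-tris(triethylsilyloxy)cyclohex-4-en-1-yl]methyl benzoate F9, and desilylation (HF·pyridine, THF) would give [1,2,3-trihydroxy-6-(4-methoxybenzyloxy)cyclohex-4-en-1-yl]methyl benzoate F10. MeC(OMe)3 with catalytic camphorsulfonic acid would tie O1 and O2, the only cis-diol, as the cyclic O1,O2-(1-methoxyethylidene) orthoacetate F11. BzCl/pyridine would acylate the remaining O3 to give the 3-O-benzoyl orthoacetate F12. Finally, 80% aqueous AcOH would open the orthoester to the secondary acetate on O2 with the tertiary O1–H free, which is 17.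

## Further compounds

F1 | step 7 | 6,7-dideoxy-2,3,4-tri-O-triethylsilyl-D-gluco-hept-6-enono-1,5-lactone | O=C1[C@H](O[Si](CC)(CC)CC)[C@@H](O[Si](CC)(CC)CC)[C@H](O[Si](CC)(CC)CC)[C@@H](C=C)O1
F2 | step 7 | 1,2,3-tris(triethylsilyloxy)cyclohex-4-ene-1-carboxylic acid (C1–C3 as in the target) | CC[Si](CC)(CC)O[C@H]1[C@H](O[Si](CC)(CC)CC)C=CC[C@]1(O[Si](CC)(CC)CC)C(=O)O
F3 | step 7 | [1,2,3-tris(triethylsilyloxy)cyclohex-4-en-1-yl]methanol | CC[Si](CC)(CC)O[C@H]1[C@H](O[Si](CC)(CC)CC)C=CC[C@]1(O[Si](CC)(CC)CC)CO
F4 | step 7 | 1-(hydroxymethyl)cyclohex-4-ene-1,2,3-triol | O[C@H]1[C@H](O)C=CC[C@]1(O)CO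
F5 | step 7 | [3-(benzoyloxy)-1,2-dihydroxycyclohex-4-en-1-yl]methyl benzoate | O[C@H]1[C@H](OC(=O)c2ccccc2)C=CC[C@]1(O)COC(=O)c1ccccc1
F6 | step 7 | [2-acetoxy-3-(benzoyloxy)-1-hydroxycyclohex-4-en-1-yl]methyl benzoate | CC(=O)O[C@H]1[C@H](OC(=O)c2ccccc2)C=CC[C@]1(O)COC(=O)c1ccccc1
F7 | step 5 | 6,7-dideoxy-7-(4,4,5,5-tetramethyl-1,3,2-dioxaborolan-2-yl)-2,3,4-tri-O-triethylsilyl-D-gluco-hept-6(E)-enono-1,5-lactone | O=C1[C@H](O[Si](CC)(CC)CC)[C@@H](O[Si](CC)(CC)CC)[C@H](O[Si](CC)(CC)CC)[C@@H](/C=C/B2OC(C)(C)C(C)(C)O2)O1
F8 | step 4 | 2,3,4-tri-O-triethylsilyl-D-glucono-1,5-lactone | O=C1[C@H](O[Si](CC)(CC)CC)[C@@H](O[Si](CC)(CC)CC)[C@H](O[Si](CC)(CC)CC)[C@@H](CO)O1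
F9 | step 10 | [6-(4-methoxybenzyloxy)-1,2,3-tris(triethylsilyloxy)cyclohex-4-en-1-yl]methyl benzoate | CC[Si](CC)(CC)O[C@H]1[C@H](O[Si](CC)(CC)CC)C=C[C@H](OCc2ccc(OC)cc2)[C@]1(O[Si](CC)(CC)CC)COC(=O)c1ccccc1
F10 | step 10 | [1,2,3-trihydroxy-6-(4-methoxybenzyloxy)cyclohex-4-en-1-yl]methyl benzoate | O[C@H]1[C@H](O)C=C[C@H](OCc2ccc(OC)cc2)[C@]1(O)COC(=O)c1ccccc1
F11 | step 10 | cyclic O1,O2-(1-methoxyethylidene) orthoacetate of F10 (orthoester carbon as a mixture) | COC1(C)O[C@H]2[C@H](O)C=C[C@H](OCc3ccc(OC)cc3)[C@]2(O1)COC(=O)c1ccccc1
F12 | step 10 | 3-O-benzoyl orthoacetate, the 3-O-benzoate of F11 | COC1(C)O[C@H]2[C@H](OC(=O)c3ccccc3)C=C[C@H](OCc3ccc(OC)cc3)[C@]2(O1)COC(=O)c1ccccc1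
A1 | alternative 1 | (1-hydroxycyclohexa-2,5-dien-1-yl)methyl benzoate | OC1(COC(=O)c2ccccc2)C=CCC=C1
A2 | alternative 1 | (2-hydroxy-7-oxabicyclo[4.1.0]hept-3-en-2-yl)methyl benzoate, oxirane syn to the hydroxyl | O2[C@H]1[C@@H]2CC=C[C@]1(O)COC(=O)c1ccccc1
A3 | alternative 2 | (1E,3E)-4-(tert-butyldimethylsilyloxy)buta-1,3-dien-1-yl benzoate | O=C(O/C=C/C=C/O[Si](C)(C)C(C)(C)C)c1ccccc1
A4 | alternative 2 | 3-(2-oxo-1,3-dioxole-4-carbonyl)-1,3-oxazolidin-2-one | O=C1OC=C(O1)C(=O)N1CCOC1=O
A5 | alternative 2 | endo cycloadduct: cyclohexene with C1–C2 cyclic carbonate, C3 benzoate, C6 silyl ether and C7 acyl oxazolidinone | O=C2O[C@H]1[C@H](OC(=O)c3ccccc3)C=C[C@H](O[Si](C)(C)C(C)(C)C)[C@]1(O2)C(=O)N1CCOC1=O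
A6 | alternative 3 | (Z)-keto aldehyde: (Z)-5-(tert-butyldimethylsilyloxy)-2,7-bis(4-methoxybenzyloxy)-6-oxohept-3-enal, configured as in A7 | O=C[C@H](OCc1ccc(OC)cc1)/C=C\[C@H](O[Si](C)(C)C(C)(C)C)C(=O)COCc1ccc(OC)cc1
A7 | alternative 3 | cis-1,2-diol with 4-methoxybenzyl ethers on O3 and O7 and a silyl ether on O6 | O[C@H]1[C@H](OCc2ccc(OC)cc2)C=C[C@H](O[Si](C)(C)C(C)(C)C)[C@]1(O)COCc1ccc(OC)cc1
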